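The retrosynthesis cuts both exocyclic bonds of the lactone, C3–C7' and C4–C7, in one operation. This gives a four-carbon butenolide, a dithiane acyl-anion equivalent of the guaiacyl ring, and a dihydrobenzofuranylmethyl bromide. The bromide is cut further at bf-C2–bf-C3 of its dihydrofuran ring, at the aryl–CH2CO2Me bond and at the benzylic ether C–O bond.
Enabling feature: the γ-butyrolactone ring (O1, C2, C3, C4, C5) carries trans arylmethyl groups on the neighbouring carbons C3 and C4 and a bare C5 methylene. This is the imprint of a nucleophile (at C4) and an electrophile (at C3) added across C3=C4 of a furan-2(5H)-one whose C5 can hold a removable chiral alkoxy group.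
Forward order: the lactone ring comes from the furan ring of furfural, and the dihydrofuran ring is closed by carbenoid C–H insertion. The three fragments are then joined in one flask, and the lactone is opened and re-closed at C5 before deprotection.
Stereochemistry: bf-C2 (S) comes from a chiral dirhodium carboxylate catalyst and bf-C3 from epimerisation to the trans ester. Lactone C4 (R) is set by the menthol-derived C5 acetal centre and C3 (R) by C4; C5 is finally reduced to CH2, so the auxiliary leaves no trace.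

Key step: step 14

Assumption: the sense of induction of the Rh2(PTTL)4 catalysts is taken from simpler 2-(benzyloxy)phenyl diazoacetates, where the S ligand series leads to 2R products. The R series is therefore used for bf-C2 = S; both antipodes of the catalyst are accessible.

Abbreviations:
- Ar = 4-(benzyloxy)-3-methoxyphenyl
- Men = (1R,2S,5R)-menthyl
- TBS = tert-butyldimethylsilyl
- PTTL = N-phthaloyl-tert-leucinate
- Bf = (2S,3R)-2-Ar-3-(TBSOCH2)-7-methoxy-2,3-dihydrobenzofuran-5-yl
- bf-C2 and bf-C3 = carbons 2 and 3 of the dihydrobenzofuran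
- C7 and C7' = the carbons attached to lactone C4 and C3

Step 1
Reactants: 1 furfural
Product: 2 5-hydroxyfuran-2(5H)-one (racemic lactol)
Conditions: O2, hν (visible), rose bengal (cat.), MeOH, 20 °C
Reagents that add atoms: dioxygen, O=O
Why: Dye-sensitised photooxygenation: singlet oxygen adds [4+2] across C2/C5 of the furan and methanol cleaves the formyl group from the endoperoxide as methyl formate, the standard entry to this γ-hydroxybutenolide; the lactol carbon is configurationally labile and needs no control.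

Step 2
Reactants: 2 5-hydroxyfuran-2(5H)-one; 3 (1R,2S,5R)-menthol
Product: 4 (5R)-5-[(1R,2S,5R)-menthyloxy]furan-2(5H)-one
Conditions: neat, 100 °C; crystallisation from petroleum ether, −20 °C; mother liquor re-equilibrated with p-TsOH (cat.) and recrystallised
Reagents that add atoms: none
Why: Thermal acetalisation of the lactol gives both C5 epimers, but only the 5R epimer crystallises and C5 equilibrates under acid through the oxocarbenium ion, so crystallisation with recycling of the mother liquor (crystallisation-driven epimerisation) should converge on 4, the menthyl group being the source of asymmetry.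

Step 3
Reactants: 5 4-(benzyloxy)-3-methoxybenzaldehyde; 6 propane-1,3-dithiol
Product: 7 2-[4-(benzyloxy)-3-methoxyphenyl]-1,3-dithiane
Conditions: BF3·OEt2 (cat.), CH2Cl2, 0 °C to rt
Reagents that add atoms: none
Why: Lewis-acid-catalysed dithioacetalisation of an aromatic aldehyde, which installs the umpolung handle and leaves the benzyl ether alone.

Step 4
Reactants: 8 3-bromo-4-hydroxy-5-methoxybenzaldehyde (5-bromovanillin); 9 [4-(benzyloxy)-3-methoxyphenyl]methanol
Product: 10 4-(ArCH2O)-3-bromo-5-methoxybenzaldehyde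
Conditions: PPh3, DIAD, THF, 0 °C to rt
Reagents that add atoms: none
Why: Mitsunobu etherification: the acidic phenol of 8 (flanked by Br and OMe, para to CHO) protonates the betaine readily and displaces the phosphonium-activated primary benzylic alcohol under neutral conditions, so no separate benzylic halide is needed and the aldehyde is untouched.

Step 5
Reactants: 10 4-(ArCH2O)-3-bromo-5-methoxybenzaldehyde
Product: 11 2-[4-(ArCH2O)-3-bromo-5-methoxyphenyl]-1,3-dioxolane
Conditions: TMSOCH2CH2OTMS, TMSOTf (cat.), CH2Cl2, −78 to −20 °C; pyridine quench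
Reagents that add atoms: 1,2-bis(trimethylsilyloxy)ethane, C[Si](C)(C)OCCO[Si](C)(C)C
Why: TMSOTf-catalysed acetalisation with the bis-silyl ether of glycol is aprotic, cold and driven by formation of the disiloxane, so the acid-sensitive p-alkoxybenzyl aryl ether survives while the aldehyde is masked against zinc enolate, methoxide and hydride.

Step 6
Reactants: 11 2-[4-(ArCH2O)-3-bromo-5-methoxyphenyl]-1,3-dioxolane; 12 methyl bromoacetate
Product: 14 methyl 2-[2-(ArCH2O)-5-(1,3-dioxolan-2-yl)-3-methoxyphenyl]acetate, via Reformatsky reagent 13 (not isolated)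
Conditions: 12, Zn dust (TMSCl-activated), THF, 40 °C; then 11, Pd2(dba)3 (cat.), XPhos (cat.), THF, 65 °C
Reagents that add atoms: zinc, [Zn] (metal of 13 only)
Why: Reformatsky–Negishi α-arylation: zerovalent palladium bearing the bulky biaryl phosphine inserts into the ortho-alkoxy C–Br bond, the weakly basic zinc enolate transmetallates and reductive elimination gives the arylacetate, conditions known to tolerate esters and acetals.

Step 7
Reactants: 14 methyl 2-[2-(ArCH2O)-5-(1,3-dioxolan-2-yl)-3-methoxyphenyl]acetate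
Product: 15 methyl 2-diazo-2-[2-(ArCH2O)-5-(1,3-dioxolan-2-yl)-3-methoxyphenyl]acetate
Conditions: p-ABSA, DBU, MeCN, 0 °C to rt
Reagents that add atoms: 4-acetamidobenzenesulfonyl azide (p-ABSA), CC(=O)Nc1ccc(cc1)S(=O)(=O)N=[N+]=[N-]
Why: Regitz diazo transfer: DBU enolises the benzylic ester and the enolate captures the sulfonyl azide, the usual way to aryl diazoacetates.

Step 8
Reactants: 15 methyl 2-diazo-2-[2-(ArCH2O)-5-(1,3-dioxolan-2-yl)-3-methoxyphenyl]acetate
Product: 16 methyl (2S,3R)-2-Ar-5-(1,3-dioxolan-2-yl)-7-methoxy-2,3-dihydrobenzofuran-3-carboxylate (cis)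
Conditions: Rh2(R-PTTL)4 (1 mol%), toluene, −60 °C
Reagents that add atoms: none
Why: Intramolecular 1,5 C–H insertion of a donor/acceptor rhodium carbenoid into the electron-rich benzylic ether CH2 closes the dihydrofuran ring (bf-C2–bf-C3 bond); the chiral carboxylate pocket selects one of the two enantiotopic hydrogens and so sets bf-C2 as S, and the concerted insertion places aryl and ester cis (3R), as known for 2-(benzyloxy)phenyl diazoacetates with this catalyst family.

Step 9
Reactants: 16 cis ester (2S,3R)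
Product: 17 methyl (2S,3S)-2-Ar-5-(1,3-dioxolan-2-yl)-7-methoxy-2,3-dihydrobenzofuran-3-carboxylate (trans)
Conditions: NaOMe (0.3 equiv), MeOH–THF, 0 °C to rt
Reagents that add atoms: none
Why: Thermodynamic epimerisation through the ester enolate inverts only bf-C3 (3R to 3S) because the cis aryl/ester pair is strained and bf-C2 has no acidic hydrogen; catalytic base, low temperature and the poor guaiacolate-type leaving group (the para aldehyde is masked) hold back E1cB opening of the ring.

Step 10
Reactants: 17 trans ester (2S,3S)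
Product: 19 (2S,3R)-2-Ar-3-(hydroxymethyl)-7-methoxy-2,3-dihydrobenzofuran-5-carbaldehyde, via acetal alcohol 18 (not isolated)
Conditions: LiAlH4, THF, 0 °C; then 1 M HCl, THF, rt
Reagents that add atoms: water, O (aldehyde oxygen of 19)
Why: Hydride reduction of the ester followed by acid hydrolysis of the aryl dioxolane in the same flask; neither stereocentre is touched (the bf-C3 descriptor changes from S to R only because CH2OH ranks below bf-C2), and hydrolysing before silylation avoids any conflict between acid and silyl ether.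

Step 11
Reactants: 19 hydroxy aldehyde
Product: 20 (2S,3R)-2-Ar-3-(TBSOCH2)-7-methoxy-2,3-dihydrobenzofuran-5-carbaldehyde (Bf-CHO)
Conditions: TBSCl, imidazole, DMF, rt
Reagents that add atoms: tert-butyldimethylsilyl chloride, CC(C)(C)[Si](C)(C)Cl
Why: Standard imidazole-promoted silylation of the only hydroxyl group, giving an ether that withstands enolate, nickel boride and KOH.

Step 12
Reactants: 20 Bf-CHO
Product: 21 Bf-CH2OH
Conditions: NaBH4, MeOH–THF, 0 °C
Reagents that add atoms: none
Why: Chemoselective borohydride reduction of the aromatic aldehyde.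

Step 13
Reactants: 21 Bf-CH2OH
Product: 22 (2S,3R)-5-(bromomethyl)-2-Ar-7-methoxy-3-(TBSOCH2)-2,3-dihydrobenzofuran (Bf-CH2Br)
Conditions: CBr4, PPh3, CH2Cl2, 0 °C
Reagents that add atoms: carbon tetrabromide, BrC(Br)(Br)Br
Why: Appel reaction: SN2 displacement of the oxyphosphonium ion by bromide under neutral conditions keeps the silyl ether and the ring benzylic C–O bond intact; the ionisable p-alkoxybenzyl bromide is passed through a short silica plug and used at once.

Step 14
Reactants: 7 2-Ar-1,3-dithiane; 4 (5R)-5-menthyloxyfuran-2(5H)-one; 22 Bf-CH2Br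
Product: 25 (3R,4R,5R)-3-(Bf-CH2)-4-(2-Ar-1,3-dithian-2-yl)-5-(menthyloxy)dihydrofuran-2(3H)-one (all-trans), via 2-lithiodithiane 23 (not isolated), via lithium enolate 24 (not isolated)
Conditions: 7, n-BuLi, THF, −78 °C; 4, −78 °C; then DMPU, 22, −78 to −10 °C; aq. NH4Cl
Reagents that add atoms: n-butyllithium, [Li]CCCC (lithium of 23 and 24 only)
Why: n-BuLi removes the C2 proton of 7, and the sulfur- and aryl-stabilised carbanion 23 adds in Michael fashion to C4 of 4 to leave lithium enolate 24, which, deaggregated by DMPU, displaces bromide from 22 through C3 in an SN2 reaction. The closest known reaction type is the tandem conjugate addition–enolate alkylation of 5-alkoxyfuran-2(5H)-ones with lithiated dithioacetals and benzylic halides. No ring is closed; the step forms the C4–C7 and C3–C7' bonds on the existing lactone ring. C4 (R) is controlled by the C5 acetal centre, whose menthyloxy group blocks one face of the planar butenolide so that 23 enters anti to it, and C3 (R) is controlled by C4, whose very large 2-aryl-dithianyl group forces 22 onto the opposite face of the enolate, giving the all-trans 3,4,5 pattern. The step needs 1,4- over 1,2-addition, secured by the soft delocalised anion and the unsubstituted β-carbon, and C-monoalkylation, secured by the reactive benzylic bromide, the low temperature and the shielding of the remaining C3 hydrogen in 25. Since 4 is a single enantiomer, any minor enantiomer carried in 22 ends up as a diastereomer of 25 and can be removed by chromatography.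

Step 15
Reactants: 25 dithianyl lactone acetal
Product: 26 (3R,4R,5R)-3-(Bf-CH2)-4-(ArCH2)-5-(menthyloxy)dihydrofuran-2(3H)-one
Conditions: NiCl2·6H2O, NaBH4, MeOH–THF, 0 °C
Reagents that add atoms: none
Why: Reductive desulfurisation with nickel boride (Ni2B) formed in the flask cleaves all four C–S bonds without touching benzyl ethers, silyl ether or acyl acetal, as known for this class of dithianyl lactones; no stereocentre is involved.

Step 16
Reactants: 26 menthyloxy lactone
Product: 29 (3R,4R)-4-(ArCH2)-3-{[(2S,3R)-2-Ar-3-(hydroxymethyl)-7-methoxy-2,3-dihydrobenzofuran-5-yl]methyl}dihydrofuran-2(3H)-one (di-O-benzyl isolappaol A), via formyl carboxylate 27 (not isolated), via hydroxy carboxylate 28 (not isolated)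
Conditions: NaBH4, KOH, EtOH–THF–H2O, 0 °C to rt; then 1 M HCl to pH 1, rt
Reagents that add atoms: potassium hydroxide, [K+].[OH-] (carboxylate oxygen and counter-ion of 27 and 28; the oxygen leaves again as water on lactonisation)
Why: Saponification of the acyl acetal expels menthoxide and unmasks C5 as an aldehyde that the borohydride already present reduces faster than it can enolise (so C4 holds), and acidification then closes the γ-lactone by 5-exo-trig attack of the new C5 hydroxyl on the acid and solvolyses the primary silyl ether.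

Step 17
Reactants: 29 di-O-benzyl isolappaol A
Product: 30 isolappaol A
Conditions: H2 (1 atm), 10% Pd/C, EtOAc–EtOH, rt
Reagents that add atoms: none
Why: Catalytic hydrogenolysis: the two aryl benzyl ethers are cleaved far faster than the secondary, ring-bound benzylic bf-C2–O bond in neutral solvent at one atmosphere, a selectivity known from phenylcoumaran neolignans, and the reaction is stopped after uptake of two equivalents of hydrogen.

Compound list
1 | furfural | O=Cc1ccco1 | starting material
2 | 5-hydroxyfuran-2(5H)-one (racemic) | O=C1C=CC(O)O1 | intermediate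
3 | (1R,2S,5R)-menthol | CC(C)[C@@H]1CC[C@@H](C)C[C@H]1O | starting material
4 | (5R)-5-[(1R,2S,5R)-menthyloxy]furan-2(5H)-one | O=C1C=C[C@H](O[C@@H]2C[C@H](C)CC[C@H]2C(C)C)O1 | intermediate
5 | 4-(benzyloxy)-3-methoxybenzaldehyde | COc1cc(C=O)ccc1OCc1ccccc1 | starting material
6 | propane-1,3-dithiol | SCCCS | starting material
7 | 2-[4-(benzyloxy)-3-methoxyphenyl]-1,3-dithiane | COc1cc(C2SCCCS2)ccc1OCc1ccccc1 | intermediate
8 | 3-bromo-4-hydroxy-5-methoxybenzaldehyde (5-bromovanillin) | COc1cc(C=O)cc(Br)c1O | starting material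
9 | [4-(benzyloxy)-3-methoxyphenyl]methanol | COc1cc(CO)ccc1OCc1ccccc1 | starting material
10 | 4-{[4-(benzyloxy)-3-methoxyphenyl]methoxy}-3-bromo-5-methoxybenzaldehyde | COc1cc(C=O)cc(Br)c1OCc1ccc(OCc2ccccc2)c(OC)c1 | intermediate
11 | 2-(4-{[4-(benzyloxy)-3-methoxyphenyl]methoxy}-3-bromo-5-methoxyphenyl)-1,3-dioxolane | COc1cc(C2OCCO2)cc(Br)c1OCc1ccc(OCc2ccccc2)c(OC)c1 | intermediate
12 | methyl bromoacetate | COC(=O)CBr | starting material
13 | (2-methoxy-2-oxoethyl)zinc bromide (Reformatsky reagent, not isolated) | COC(=O)C[Zn]Br | intermediate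
14 | methyl 2-[2-{[4-(benzyloxy)-3-methoxyphenyl]methoxy}-5-(1,3-dioxolan-2-yl)-3-methoxyphenyl]acetate | COC(=O)Cc1cc(C2OCCO2)cc(OC)c1OCc1ccc(OCc2ccccc2)c(OC)c1 | intermediate
15 | methyl 2-diazo-2-[2-{[4-(benzyloxy)-3-methoxyphenyl]methoxy}-5-(1,3-dioxolan-2-yl)-3-methoxyphenyl]acetate | COC(=O)C(=[N+]=[N-])c1cc(C2OCCO2)cc(OC)c1OCc1ccc(OCc2ccccc2)c(OC)c1 | intermediate
16 | methyl (2S,3R)-2-[4-(benzyloxy)-3-methoxyphenyl]-5-(1,3-dioxolan-2-yl)-7-methoxy-2,3-dihydrobenzofuran-3-carboxylate (cis) | O1CCOC1c1cc(OC)c2c(c1)[C@@H](C(=O)OC)[C@@H](c1ccc(OCc3ccccc3)c(OC)c1)O2 | intermediate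
17 | methyl (2S,3S)-2-[4-(benzyloxy)-3-methoxyphenyl]-5-(1,3-dioxolan-2-yl)-7-methoxy-2,3-dihydrobenzofuran-3-carboxylate (trans) | O1CCOC1c1cc(OC)c2c(c1)[C@H](C(=O)OC)[C@@H](c1ccc(OCc3ccccc3)c(OC)c1)O2 | intermediate
18 | [(2S,3R)-2-[4-(benzyloxy)-3-methoxyphenyl]-5-(1,3-dioxolan-2-yl)-7-methoxy-2,3-dihydrobenzofuran-3-yl]methanol (not isolated) | O1CCOC1c1cc(OC)c2c(c1)[C@H](CO)[C@@H](c1ccc(OCc3ccccc3)c(OC)c1)O2 | intermediate
19 | (2S,3R)-2-[4-(benzyloxy)-3-methoxyphenyl]-3-(hydroxymethyl)-7-methoxy-2,3-dihydrobenzofuran-5-carbaldehyde | O=Cc1cc(OC)c2c(c1)[C@H](CO)[C@@H](c1ccc(OCc3ccccc3)c(OC)c1)O2 | intermediate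
20 | (2S,3R)-2-[4-(benzyloxy)-3-methoxyphenyl]-3-(tert-butyldimethylsilyloxymethyl)-7-methoxy-2,3-dihydrobenzofuran-5-carbaldehyde | O=Cc1cc(OC)c2c(c1)[C@H](CO[Si](C)(C)C(C)(C)C)[C@@H](c1ccc(OCc3ccccc3)c(OC)c1)O2 | intermediate
21 | [(2S,3R)-2-[4-(benzyloxy)-3-methoxyphenyl]-3-(tert-butyldimethylsilyloxymethyl)-7-methoxy-2,3-dihydrobenzofuran-5-yl]methanol | OCc1cc(OC)c2c(c1)[C@H](CO[Si](C)(C)C(C)(C)C)[C@@H](c1ccc(OCc3ccccc3)c(OC)c1)O2 | intermediate
22 | (2S,3R)-5-(bromomethyl)-2-[4-(benzyloxy)-3-methoxyphenyl]-7-methoxy-3-(tert-butyldimethylsilyloxymethyl)-2,3-dihydrobenzofuran | BrCc1cc(OC)c2c(c1)[C@H](CO[Si](C)(C)C(C)(C)C)[C@@H](c1ccc(OCc3ccccc3)c(OC)c1)O2 | intermediate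
23 | 2-lithio-2-[4-(benzyloxy)-3-methoxyphenyl]-1,3-dithiane (not isolated) | COc1cc(C2([Li])SCCCS2)ccc1OCc1ccccc1 | intermediate
24 | lithium enolate of (4R,5R)-4-(2-aryl-1,3-dithian-2-yl)-5-(menthyloxy)dihydrofuran-2(3H)-one (not isolated) | COc1cc(C2(SCCCS2)[C@H]2[C@H](O[C@@H]3C[C@H](C)CC[C@H]3C(C)C)OC(O[Li])=C2)ccc1OCc1ccccc1 | intermediate
25 | (3R,4R,5R)-3-(dihydrobenzofuranylmethyl)-4-[2-aryl-1,3-dithian-2-yl]-5-(menthyloxy)dihydrofuran-2(3H)-one, all-trans | COc1cc(C2(SCCCS2)[C@H]2[C@H](O[C@@H]3C[C@H](C)CC[C@H]3C(C)C)OC(=O)[C@@H]2Cc2cc(OC)c3c(c2)[C@H](CO[Si](C)(C)C(C)(C)C)[C@@H](c2ccc(OCc4ccccc4)c(OC)c2)O3)ccc1OCc1ccccc1 | intermediate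
26 | (3R,4R,5R)-3-(dihydrobenzofuranylmethyl)-4-[4-(benzyloxy)-3-methoxybenzyl]-5-(menthyloxy)dihydrofuran-2(3H)-one | COc1cc(C[C@H]2[C@H](O[C@@H]3C[C@H](C)CC[C@H]3C(C)C)OC(=O)[C@@H]2Cc2cc(OC)c3c(c2)[C@H](CO[Si](C)(C)C(C)(C)C)[C@@H](c2ccc(OCc4ccccc4)c(OC)c2)O3)ccc1OCc1ccccc1 | intermediate
27 | potassium (2R,3R)-2-(Bf-methyl)-3-formyl-4-[4-(benzyloxy)-3-methoxyphenyl]butanoate (not isolated) | COc1cc(C[C@@H](C=O)[C@H](C(=O)[O-])Cc2cc(OC)c3c(c2)[C@H](CO[Si](C)(C)C(C)(C)C)[C@@H](c2ccc(OCc4ccccc4)c(OC)c2)O3)ccc1OCc1ccccc1.[K+] | intermediate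
28 | potassium (2R,3R)-2-(Bf-methyl)-3-(hydroxymethyl)-4-[4-(benzyloxy)-3-methoxyphenyl]butanoate (not isolated) | COc1cc(C[C@@H](CO)[C@H](C(=O)[O-])Cc2cc(OC)c3c(c2)[C@H](CO[Si](C)(C)C(C)(C)C)[C@@H](c2ccc(OCc4ccccc4)c(OC)c2)O3)ccc1OCc1ccccc1.[K+] | intermediate
29 | di-O-benzyl isolappaol A, (3R,4R) lactone, (2S,3R) dihydrobenzofuran, free CH2OH | COc1cc(C[C@H]2COC(=O)[C@@H]2Cc2cc(OC)c3c(c2)[C@H](CO)[C@@H](c2ccc(OCc4ccccc4)c(OC)c2)O3)ccc1OCc1ccccc1 | intermediate
30 | isolappaol A | COc1cc(C[C@H]2COC(=O)[C@@H]2Cc2cc(OC)c3c(c2)[C@H](CO)[C@@H](c2ccc(O)c(OC)c2)O3)ccc1O | target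

Total step count: 17. Longest linear sequence: 14 steps (steps 4–17, from 8 to 30). Compounds 1, 3, 5, 6, 8, 9 and 12 are catalogue chemicals.

Steps most likely to fail

1. Step 14.
- Risk: the hindered enolate 24 may be alkylated too slowly. On warming it would then revert by retro-Michael loss of 23 or exchange protons, while the ionisable p-alkoxybenzyl bromide decays.
- Fallback: it sets out from aldehyde 20 (with 4 and 7) and comes back to the route at 26, bypassing steps 12 and 13.
- Enolate 24, generated as before, is intercepted at −78 °C by 20 in an aldol reaction. This is much faster than the SN2 step and should give the C7' carbinol aldol adduct F1. The carbinol epimers are of no consequence, and the anti relation at C3/C4 is unchanged.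
- NiCl2·6H2O/NaBH4 then removes the sulfur to give the desulfurised carbinol F2.
- 1,1'-Thiocarbonyldiimidazole (DMAP, 1,2-dichloroethane, 60 °C) converts the hydroxyl group into the imidazole-1-carbothioate F3.
- Barton–McCombie reduction (Bu3SnH, AIBN, toluene, 90 °C) erases the C7' oxygen through the benzylic radical to give 26.

2. Step 8.
- Risk: discrimination between the two enantiotopic benzylic hydrogens may be poor with the extra 3-methoxy group next to the ether oxygen, so that bf-C2 is set with insufficient selectivity.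
- Fallback: catalyst control is given up for a classical resolution. It sets out from scalemic 19 and comes back at 19.
- The alcohol is esterified with (S)-2-methoxy-2-phenylacetic acid (DCC, DMAP, CH2Cl2) to the (S)-O-methylmandelate F4.
- The diastereomers are separated by crystallisation or chromatography, and K2CO3 in MeOH releases 19 as a single enantiomer.

3. Step 17.
- Risk: hydrogenolysis may run on to the benzylic bf-C2–O bond of the dihydrofuran ring, or residual sulfur may poison the catalyst.
- Fallback: the reductive method is replaced by a Lewis-acid debenzylation. It sets out from 29 and comes back at 30.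
- BCl3 is used with pentamethylbenzene as benzyl-cation scavenger in CH2Cl2 at −78 °C. Chelation of boron between each benzyloxy oxygen and its neighbouring methoxy oxygen directs cleavage to the two guaiacyl benzyl ethers.
- No compound outside the list is made (F0).

Further compounds
F1 | step 14 | aldol adduct: 25 with C7'H(OH) in place of C7'H2 (carbinol epimers) | COc1cc(C2(SCCCS2)[C@H]2[C@H](O[C@@H]3C[C@H](C)CC[C@H]3C(C)C)OC(=O)[C@@H]2C(O)c2cc(OC)c3c(c2)[C@H](CO[Si](C)(C)C(C)(C)C)[C@@H](c2ccc(OCc4ccccc4)c(OC)c2)O3)ccc1OCc1ccccc1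
F2 | step 14 | desulfurised carbinol: 26 with C7'H(OH) in place of C7'H2 | COc1cc(C[C@H]2[C@H](O[C@@H]3C[C@H](C)CC[C@H]3C(C)C)OC(=O)[C@@H]2C(O)c2cc(OC)c3c(c2)[C@H](CO[Si](C)(C)C(C)(C)C)[C@@H](c2ccc(OCc4ccccc4)c(OC)c2)O3)ccc1OCc1ccccc1
F3 | step 14 | imidazole-1-carbothioate (O-ester) of F2 | COc1cc(C[C@H]2[C@H](O[C@@H]3C[C@H](C)CC[C@H]3C(C)C)OC(=O)[C@@H]2C(OC(=S)n5ccnc5)c2cc(OC)c3c(c2)[C@H](CO[Si](C)(C)C(C)(C)C)[C@@H](c2ccc(OCc4ccccc4)c(OC)c2)O3)ccc1OCc1ccccc1
F4 | step 8 | (S)-O-methylmandelate of (2S,3R)-19 | O=Cc1cc(OC)c2c(c1)[C@H](COC(=O)[C@@H](OC)c1ccccc1)[C@@H](c1ccc(OCc3ccccc3)c(OC)c1)O2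
F0 | step 17 | none | none
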